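Start from D: in the proposed steps each D and each E spends one X, so when X is gone, D and E together equal the X charged.

- Thursday's: Z 0.10 M; X 1 equiv; J 1 equiv (fed, over 15 h); the very flask that is asked about, followed so far; the fed solution adds 1.0 times the starting volume
- flask: Z 0.10 M; X 1.00 equiv; J 1.00 equiv (fed, over 15 h); time 15 d; the fed solution adds 1.0 times the starting volume

1. at 15 d, what has stopped the reaction, if anything has (for what has run out or reacted, a solid counts together with what of it has only dissolved) (all of Z has reacted / forward and back rates have come level / it is still moving / X has run out first)
2. the D standing at 15 d, as a percentage of the Z charged

- charges are per starting volume, the dose included; the dosed solution carries all of it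
- as a solid, counted per litre of solution: Z
- steps that have been proposed: G + X -> D; J + X -> E; Z <-> G
- at the start none of Z is in solution
- what has only dissolved of Z counts as not reacted
- the reaction counts as stopped when no species that holds the Z changes by six tenths of a point or more over the second half of the time

Thursday's run (percent of the Z charged)

| time / h | D / % |
|---|---|
| 5.00 | 13 |
| 10.0 | 23 |
| 15.0 | 27 |
| 20.0 | 32 |
| 25.0 | 31 |
| 30.0 | 31 |

(standard deviation of a reading: 1.5 percentage points)

Thursday's readings from 20.0 h on average 31.3% of the X charged. Call D at rest, as a fraction of the X charged, the X share. Take an even split between the two routes as the zero of the scale: it gives one half, and Thursday's flask stands lower.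

First estimate: D in this flask stays at the X share. Object that Z may have run out. But D at that level leaves 68.7% of the Z charged not turned into D, so drop this. Object next that forward and back rates have come level. But the proposed step to D has a single arrow, so drop this too.

The serious doubt is a slow tail. The readings fall by 1 percentage point from 20.0 h to 30.0 h, less than the scatter, yet 15 d is far longer than that run. Reckon the balance instead: if X is gone, E is 68.7% of the charge, and J stands near 31.3% of its own charge, ready to take any trace of X. Commit to X as the limiting reagent and D at 31.3%, give or take 0.87 points, with any tail pointing upward.

The forecast says X has run out first, with D at 32%, between 30% and 34.5%, a little above this reckoning. Its ground: “Once X is gone, D stops”.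

The flask gives 32.6% at 15 d: X has run out first, with X at 0% of its charge, so its X share is 32.6%.

    G + X → D (k = 0.210 L mol⁻¹ min⁻¹)
    J + X → E (k = 0.0950 L mol⁻¹ min⁻¹)
    Z ⇌ G, rate k3*(cs3 - [G]) while solid is left; crystals form when [G] > cs3 (solubility = 4.60 mM, k = 0.0150 min⁻¹)

A charge of 1.11 equiv of X, all else held, moves D by 5 points, and that is the kind of run that would part from the forecast. Now apply the X share to the neighbour flask charged with 1.70 equiv of X: it predicts 53.2% of D, but that flask stands at 74.0%, a share of 43.5%, higher than Thursday's and still below the even split. The other 56.5% of that flask's X went to E, and its J stands at 4.0% of its charge.

The earlier runs and the new flask are simulated with made-up constants, and the scatter is random.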